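**Retrosynthetic overview**
- Target 13 comes from triol 10 by esterifying its two primary hydroxyls with isobutyryl chloride 11; 10 comes from arene 8 by one mild acid hydrolysis of the silyl ether and the acetonide.
- Feature used: in the benzene ring (the only ring of 13) the carbinol-bearing carbon C1 and the methoxy-bearing carbon C2 are neighbours and correspond to the two sp carbons of a methoxyalkyne; ring carbons C3–C6, with the methyl on C4, correspond to diene carbons C3–C6 of 4-methyl-2-pyrone.
- Key disconnection: arene bonds C1–C6 and C2–C3, made by [4+2] addition of ynol ether 5 across C6 and C3 of pyrone 6 followed by loss of CO2. This builds the benzene ring, the only ring formed in the route (the dioxane ring is bought in ketone 2 and opened in step 3).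
- Ynol ether 5 comes from ketone 2 and lithium methoxyacetylide 3 (made from chloroacetal 1), with O-silylation in the same flask.

Key step: step 2

Remark: 13 is achiral (the carbinol carbon bears two identical acyloxymethyl arms); the stereocentres of the transient compounds 7 and 12 are racemic and do not persist.

**Route**

Step 1
Reactants: 1 chloroacetaldehyde dimethyl acetal (2-chloro-1,1-dimethoxyethane); 2 2,2-dimethyl-1,3-dioxan-5-one
Product: 5 5-(methoxyethynyl)-2,2-dimethyl-5-(trimethylsilyloxy)-1,3-dioxane, via lithium methoxyacetylide 3 (not isolated), via lithium alkoxide 4 (not isolated)
Conditions: Et2NH, n-BuLi, THF, 0 °C (LiNEt2, 2.9 equiv per 1); 1 (1.5 equiv), 0 °C, 2 h; 2 (1.0 equiv), −78 °C; TMSCl (excess), −78 °C → rt; cold aq NaHCO3; Et3N-deactivated silica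
Reagents that add atoms: chlorotrimethylsilane C[Si](C)(C)Cl
Why: LiNEt2 strips methanol and then HCl from the chloroacetal and deprotonates the resulting methoxyethyne, and the lithium acetylide so formed undergoes 1,2-addition to the ketone carbonyl followed by O-silylation of the tertiary alkoxide (acetylide addition to a ketone with in situ silyl ether formation), the base being kept just below three equivalents per acetal so that no free amide is left to enolise 2; no stereocentre arises because C5 of the dioxane carries two identical ring arms.

Step 2
Reactants: 5 5-(methoxyethynyl)-2,2-dimethyl-5-(trimethylsilyloxy)-1,3-dioxane; 6 4-methyl-2H-pyran-2-one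
Product: 8 5-(2-methoxy-4-methylphenyl)-2,2-dimethyl-5-(trimethylsilyloxy)-1,3-dioxane, via bridged lactone 7 (not isolated)
Conditions: 6 (3 equiv), mesitylene, BHT (cat), sealed tube, argon, 170 °C, −CO2; Et3N-deactivated silica
Reagents that add atoms: none
Why: The electron-poor pyrone diene (C3=C4–C5=C6) and the electron-rich ynol ether should combine in a concerted, asynchronous inverse-electron-demand [4+2] cycloaddition to the bridged lactone 7, which loses CO2 by retro-[4+2] under the same conditions and thereby aromatises. The closest known reaction type is the thermal benzannulation of 2-pyrones with alkynes, including donor-substituted alkynes such as ynamines and alkoxyalkynes, which likewise ends in extrusion of CO2; this pairing of a non-activated pyrone with a hindered ynol ether is untested. The benzene ring is closed by the intermolecular cycloaddition itself, in which both new ring bonds form (arene C1–C6 from the side-chain-bearing alkyne carbon to pyrone C6, arene C2–C3 from the methoxy-bearing alkyne carbon to pyrone C3), and decarboxylation then removes the lactone bridge. No stereocentre survives, since the two bridgehead centres of 7 are erased on aromatisation. The step needs regioselectivity, and the substrate secures it in two ways: the nucleophilic alkyne carbon beta to oxygen, which carries the dioxanyl group, bonds to the electrophilic and unsubstituted C6 of the dienyl lactone, and the bulky quaternary substituent thereby also avoids C3, which is flanked by the C4 methyl and the lactone carbonyl. The methyl ynol ether has no beta hydrogen for retro-ene fragmentation to a ketene, and the silyl cap on the propargylic oxygen suppresses Meyer–Schuster-type isomerisation, so the dienophile should tolerate the forcing temperature that the pyrone requires.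

Step 3
Reactants: 8 5-(2-methoxy-4-methylphenyl)-2,2-dimethyl-5-(trimethylsilyloxy)-1,3-dioxane
Product: 10 2-(2-methoxy-4-methylphenyl)propane-1,2,3-triol, via carbinol acetonide 9 (not isolated)
Conditions: AcOH–H2O–THF (3:1:1), rt; toluene azeotrope
Reagents that add atoms: none
Why: Acid-catalysed hydrolysis should remove the labile tertiary trimethylsilyl ether first and then the six-membered isopropylidene acetal, while ionisation of the tertiary benzylic carbinol in this weak acid is disfavoured by its two beta-oxygen substituents.

Step 4
Reactants: 10 2-(2-methoxy-4-methylphenyl)propane-1,2,3-triol; 11 isobutyryl chloride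
Product: 13 2-hydroxy-2-(2-methoxy-4-methylphenyl)propane-1,3-diyl bis(2-methylpropanoate), via mono-isobutyrate 12 (not isolated)
Conditions: 11 (2.2 equiv), pyridine, CH2Cl2, 0 °C → rt
Reagents that add atoms: isobutyryl chloride (11) CC(C)C(=O)Cl
Why: Acylation by an acid chloride with pyridine and no nucleophilic catalyst should esterify the two unhindered primary hydroxyls and leave the tertiary benzylic hydroxyl untouched, and because the two arms are equivalent the mono-ester 12 converges on 13.

**Compound list**
1 | chloroacetaldehyde dimethyl acetal (2-chloro-1,1-dimethoxyethane) | COC(CCl)OC | starting material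
2 | 2,2-dimethyl-1,3-dioxan-5-one | CC1(C)OCC(=O)CO1 | starting material
3 | lithium methoxyacetylide | [Li]C#COC | intermediate
4 | lithium 5-(methoxyethynyl)-2,2-dimethyl-1,3-dioxan-5-olate | [Li]OC1(C#COC)COC(C)(C)OC1 | intermediate
5 | 5-(methoxyethynyl)-2,2-dimethyl-5-(trimethylsilyloxy)-1,3-dioxane | COC#CC1(O[Si](C)(C)C)COC(C)(C)OC1 | intermediate
6 | 4-methyl-2H-pyran-2-one | CC1=CC(=O)OC=C1 | starting material
7 | 6-[2,2-dimethyl-5-(trimethylsilyloxy)-1,3-dioxan-5-yl]-5-methoxy-8-methyl-2-oxabicyclo[2.2.2]octa-5,7-dien-3-one (racemic; bridgehead configuration fixed by the bicycle) | O=C1OC2C=C(C)C1C(OC)=C2C3(O[Si](C)(C)C)COC(C)(C)OC3 | intermediate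
8 | 5-(2-methoxy-4-methylphenyl)-2,2-dimethyl-5-(trimethylsilyloxy)-1,3-dioxane | COc1cc(C)ccc1C1(O[Si](C)(C)C)COC(C)(C)OC1 | intermediate
9 | 5-(2-methoxy-4-methylphenyl)-2,2-dimethyl-1,3-dioxan-5-ol | COc1cc(C)ccc1C1(O)COC(C)(C)OC1 | intermediate
10 | 2-(2-methoxy-4-methylphenyl)propane-1,2,3-triol | COc1cc(C)ccc1C(O)(CO)CO | intermediate
11 | isobutyryl chloride (2-methylpropanoyl chloride) | CC(C)C(=O)Cl | starting material
12 | 2,3-dihydroxy-2-(2-methoxy-4-methylphenyl)propyl 2-methylpropanoate (racemic) | COc1cc(C)ccc1C(O)(CO)COC(=O)C(C)C | intermediate
13 | 2-hydroxy-2-(2-methoxy-4-methylphenyl)propane-1,3-diyl bis(2-methylpropanoate) | COc1cc(C)ccc1C(O)(COC(=O)C(C)C)COC(=O)C(C)C | target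

**Step count**
Total step count: 4. Longest linear sequence: 4 steps (1 → 5 → 8 → 10 → 13).

**Steps most likely to fail**

1. Step 2. The cycloaddition between a pyrone without an activating group and a dienophile with a fully substituted propargylic carbon may be too slow. Thermal decomposition or oligomerisation of the ynol ether, or loss of the silyl group followed by isomerisation to an unsaturated ester, could then outrun arene formation. Leakage of regiochemistry to the 2-methoxy-5-methyl isomer is the second possible failure. Very high pressure (10–15 kbar, CH2Cl2, 40–60 °C) would be tried first, but that is only a change of conditions. The fallback gives up the cycloaddition and forms the aryl–carbinol bond by organometallic addition. Commercial 1-bromo-2-methoxy-4-methylbenzene undergoes bromine–lithium exchange with n-BuLi in THF at −78 °C to give (2-methoxy-4-methylphenyl)lithium F1. This adds to ketone 2 to give lithium 5-(2-methoxy-4-methylphenyl)-2,2-dimethyl-1,3-dioxan-5-olate F2, which aqueous NH4Cl converts into carbinol acetonide 9. The fallback sets out from compound 2 and comes back to the route at compound 9, which is then carried through the acid treatment of step 3 to triol 10.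

2. Step 1. The ketone may be enolised by residual amide or by the basic acetylide instead of being attacked at carbon. The hindered alkoxide may be only partly silylated because lithium methoxide and diethylamine compete for the silyl chloride. The ynol ether may also be hydrated or rearranged by adventitious acid during work-up. The fallback separates the operations and uses an isolated, amine-free alkyne. Compound 1 is treated with NaNH2 in liquid NH3 to give sodium methoxyacetylide F3. Cold saturated aqueous NaCl then liberates methoxyethyne F4, which is distilled. n-BuLi in THF at −78 °C converts F4 into compound 3, free of amine and alkoxide, and this adds to 2 to give compound 4. A NaHCO3 quench gives 5-(methoxyethynyl)-2,2-dimethyl-1,3-dioxan-5-ol F5, which is isolated on base-washed silica and silylated under neutral conditions with N-(trimethylsilyl)imidazole in CH2Cl2. The fallback sets out from compound 1 and comes back at compound 5.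

3. Step 4. Discrimination among the three hydroxyls may be imperfect: the reaction may stall at mono-ester 12, or the tertiary benzylic hydroxyl may be partly acylated when the reaction is pushed. The pyridinium chloride formed may also promote ionisation at the benzylic carbinol. The fallback replaces the acid chloride by an enzymatic transesterification. Triol 10 is treated with excess vinyl 2-methylpropanoate and immobilised Candida antarctica lipase B in tert-butyl methyl ether at 40 °C. The lipase acylates only primary hydroxyls under neutral conditions, and tautomerisation of the released vinyl alcohol to acetaldehyde makes each acylation irreversible. The fallback sets out from compound 10, passes through compound 12 and comes back at compound 13; no compound outside the list arises (entry F0 below).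

**Further compounds**
F1 | step 2 | (2-methoxy-4-methylphenyl)lithium | [Li]c1ccc(C)cc1OC
F2 | step 2 | lithium 5-(2-methoxy-4-methylphenyl)-2,2-dimethyl-1,3-dioxan-5-olate | [Li]OC1(c2ccc(C)cc2OC)COC(C)(C)OC1
F3 | step 1 | sodium methoxyacetylide | [Na]C#COC
F4 | step 1 | methoxyethyne | COC#C
F5 | step 1 | 5-(methoxyethynyl)-2,2-dimethyl-1,3-dioxan-5-ol | COC#CC1(O)COC(C)(C)OC1
F0 | step 4 | none | none
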